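**Retrosynthetic overview** (chain numbering of the nonadecane skeleton: C1–C5 pentyl, C18=C19 vinyl; O1 = ring oxygen; ring = O1–C6–C7–C8–C9)
1. Target 15 ⇐ C10 ketone 14 (Felkin–Anh reduction sets 10R) ⇐ C7–OH + octadecanoyl chloride.
2. Oxolane O1–C6–C7–C8–C9 ⇐ oxetane O1–C6–C7–C8 (4) + C9 of epoxide 7 (C9–C19). C9 is lithiated, so the C8–C9 bond joins two oxygen-bearing, natively electrophilic carbons by polarity reversal; O1 then re-closes on C9.
3. Enabling feature: ring carbon C9 carries O1 and is vicinal to the C10 carbinol (an opened C9–C10 epoxide), and its ring neighbour C8 is an unsubstituted CH2 that can sit on O1 in a four-membered ring. C9 can therefore be inserted into the O1–C8 bond.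
4. Stereocentres: C6 bought ((S)-oct-1-yn-3-ol); C7 by substrate-controlled reduction; C10 by kinetic resolution, relayed to C9 in the key step. The trans-lithiation gives the 9,10-erythro relationship, so C10 is then reset by oxidation and reduction.
5. Ring order: oxetane (step 1), then oxolane (step 6).

Key step: step 6

Assumption: (S)-oct-1-yn-3-ol, undeca-1,10-diene and octadecanoyl chloride are taken as commercial; the (S,S)-(salen)Co catalyst is assumed to be the antipode that leaves the (S)-epoxide, otherwise its mirror image is used.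

Step 1
Reactants: 1 (S)-oct-1-yn-3-ol
Product: 2 (2S)-2-pentyloxetan-3-one
Conditions: (2-biphenyl)Cy2PAuNTf2 (5 mol%), methyl 5-bromonicotinate N-oxide, HNTf2, DCE, rt
Reagents that add atoms: methyl 5-bromopyridine-3-carboxylate 1-oxide, COC(=O)c1cc(Br)c[n+]([O-])c1
Why: Gold-catalysed alkyne oxidation gives an α-oxo gold carbene at C8 that inserts into the propargylic O–H bond and closes the four-membered ring, a known route from secondary propargylic alcohols to oxetan-3-ones; C6 is not involved and should keep its configuration.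

Step 2
Reactants: 2 (2S)-2-pentyloxetan-3-one
Product: 3 (2S,3S)-2-pentyloxetan-3-ol
Conditions: L-Selectride, THF, −78 °C
Reagents that add atoms: none
Why: Ketone reduction under 1,2-substrate control: the bulky hydride should attack the nearly planar four-membered ring anti to the C6 pentyl group, placing the C7 hydroxyl cis to pentyl (7S), as in reductions of 2-substituted cyclobutanones.

Step 3
Reactants: 3 (2S,3S)-2-pentyloxetan-3-ol
Product: 4 tert-butyldimethyl{[(2S,3S)-2-pentyloxetan-3-yl]oxy}silane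
Conditions: TBSCl, imidazole, DMF, rt
Reagents that add atoms: tert-butyldimethylsilyl chloride, CC(C)(C)[Si](C)(C)Cl
Why: Standard silylation of a secondary alcohol; the silyl ether tolerates the organolithium and BF3 of step 6.

Step 4
Reactants: 5 undeca-1,10-diene
Product: 6 rac-2-(non-8-en-1-yl)oxirane
Conditions: mCPBA (0.5 equiv), CH2Cl2, 0 °C
Reagents that add atoms: mCPBA, OOC(=O)c1cccc(Cl)c1
Why: Prilezhaev epoxidation; with the symmetrical diene in excess the mono-epoxide should dominate and unreacted diene is recovered.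

Step 5
Reactants: 6 rac-2-(non-8-en-1-yl)oxirane
Product: 7 (2S)-2-(non-8-en-1-yl)oxirane
Conditions: (S,S)-(salen)Co(III)OAc (0.5 mol%), H2O (0.55 equiv), THF, 0 °C → rt
Reagents that add atoms: none
Why: Jacobsen hydrolytic kinetic resolution: the catalyst hydrolyses the (R)-epoxide and leaves the (S)-epoxide, fixing C10 by catalyst control.

Step 6
Reactants: 4 tert-butyldimethyl{[(2S,3S)-2-pentyloxetan-3-yl]oxy}silane; 7 (2S)-2-(non-8-en-1-yl)oxirane
Product: 10 (1S)-1-[(2R,4S,5S)-4-[(tert-butyldimethylsilyl)oxy]-5-pentyloxolan-2-yl]dec-9-en-1-ol, via oxiranyllithium 8 (not isolated), via epoxy alcohol 9 (not isolated)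
Conditions: 7 (2 equiv), s-BuLi, N,N′-dibutylbispidine, hexane, −90 °C; cannulate into 4 + BF3·OEt2, Et2O, −90 → −78 °C; aq. NaHCO3; then CSA (cat.), CH2Cl2, 0 °C → rt
Reagents that add atoms: none
Why: Proposed new method: s-BuLi/diamine should remove the terminal epoxide proton trans to the chain of 7 to give the configurationally stable oxiranyllithium 8, a C9 carbanion that carries its own leaving group; 8 should open the BF3-activated oxetane 4 by SN2 attack at the unsubstituted C8 with retention at C9, and the freed O1 hydroxyl of 9 then opens the trans-epoxide at C9 with inversion under acid, so that C9 is inserted into the O1–C8 bond and the oxetane O1–C6–C7–C8 becomes the oxolane O1–C6–C7–C8–C9. The closest known reaction types are the trapping of trans-α-lithiated terminal epoxides by silyl, stannyl, carbonyl and boron electrophiles with retention, the BF3-promoted opening of oxetanes by organolithiums at the less hindered carbon, and the one-carbon ring expansion of oxetanes by dimethylsulfoxonium methylide, which follows the same open-then-reclose course with an unsubstituted carbon. The only ring closed is the oxolane, by 5-exo-tet epoxide opening, which should be favoured over 6-endo attack at C10 for a dialkyl epoxide. The new stereocentre C9 is controlled by the resolved C10 centre through the trans-lithiation and two stereospecific events (retention on alkylation, inversion on closure), which should give 9R and leave a 10S carbinol; C6 and C7 are untouched. The step needs opening at C8 and not at C6, secured by primary versus secondary substitution, and survival of the carbenoid 8, secured by −90 °C, the diamine ligand and addition to the pre-complexed oxetane.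

Step 7
Reactants: 10 (1S)-1-[(2R,4S,5S)-4-[(tert-butyldimethylsilyl)oxy]-5-pentyloxolan-2-yl]dec-9-en-1-ol
Product: 11 1-[(2R,4S,5S)-4-[(tert-butyldimethylsilyl)oxy]-5-pentyloxolan-2-yl]dec-9-en-1-one
Conditions: Dess–Martin periodinane, CH2Cl2, rt
Reagents that add atoms: none
Why: Dess–Martin oxidation of the secondary carbinol under neutral conditions removes the relay centre C10; the silyl ether, the alkene and the now α-keto centre C9 should be unaffected.

Step 8
Reactants: 11 1-[(2R,4S,5S)-4-[(tert-butyldimethylsilyl)oxy]-5-pentyloxolan-2-yl]dec-9-en-1-one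
Product: 12 1-[(2R,4S,5S)-4-hydroxy-5-pentyloxolan-2-yl]dec-9-en-1-one
Conditions: HF·pyridine, THF, 0 °C → rt
Reagents that add atoms: none
Why: Fluoride-induced Si–O cleavage under mildly acidic conditions, chosen over basic TBAF to avoid enolisation at C9; the C7 hydroxyl is trans to the acyl chain and cannot form a hemiketal.

Step 9
Reactants: 12 1-[(2R,4S,5S)-4-hydroxy-5-pentyloxolan-2-yl]dec-9-en-1-one; 13 octadecanoyl chloride
Product: 14 (2S,3S,5R)-5-(dec-9-enoyl)-2-pentyloxolan-3-yl octadecanoate
Conditions: pyridine, DMAP (cat.), CH2Cl2, 0 °C → rt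
Reagents that add atoms: none
Why: DMAP-catalysed acylation of the only hydroxyl group (C7–OH); no stereocentre is touched.

Step 10
Reactants: 14 (2S,3S,5R)-5-(dec-9-enoyl)-2-pentyloxolan-3-yl octadecanoate
Product: 15 (2S,3S,5R)-5-[(1R)-1-hydroxydec-9-en-1-yl]-2-pentyloxolan-3-yl octadecanoate
Conditions: L-Selectride (1.1 equiv), THF, −78 °C
Reagents that add atoms: none
Why: Felkin–Anh (non-chelated) reduction of the α-alkoxy ketone: with the C9–O1 bond anti to the incoming bulky hydride the threo carbinol (10R) should form, the usual sense for 2-acyloxolanes with this reagent; the ester and the terminal alkene should react much more slowly at −78 °C.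

**Compound list**
1 | (S)-oct-1-yn-3-ol | CCCCC[C@H](O)C#C | starting material
2 | (2S)-2-pentyloxetan-3-one | O=C1CO[C@H]1CCCCC | intermediate
3 | (2S,3S)-2-pentyloxetan-3-ol (cis) | CCCCC[C@@H]1OC[C@@H]1O | intermediate
4 | tert-butyldimethyl{[(2S,3S)-2-pentyloxetan-3-yl]oxy}silane | CCCCC[C@@H]1OC[C@@H]1O[Si](C)(C)C(C)(C)C | intermediate
5 | undeca-1,10-diene | C=CCCCCCCCC=C | starting material
6 | rac-2-(non-8-en-1-yl)oxirane | C=CCCCCCCCC1CO1 | intermediate
7 | (2S)-2-(non-8-en-1-yl)oxirane | C=CCCCCCCC[C@H]1CO1 | intermediate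
8 | [(2S,3S)-3-(non-8-en-1-yl)oxiran-2-yl]lithium (Li trans to the chain) | [Li][C@@H]1O[C@H]1CCCCCCCC=C | intermediate
9 | (6S,7S)-7-[(tert-butyldimethylsilyl)oxy]-8-[(2S,3S)-3-(non-8-en-1-yl)oxiran-2-yl]octan-6-ol | CCCCC[C@H](O)[C@@H](O[Si](C)(C)C(C)(C)C)C[C@@H]1O[C@H]1CCCCCCCC=C | intermediate
10 | (1S)-1-[(2R,4S,5S)-4-[(tert-butyldimethylsilyl)oxy]-5-pentyloxolan-2-yl]dec-9-en-1-ol | C=CCCCCCCC[C@H](O)[C@H]1C[C@H](O[Si](C)(C)C(C)(C)C)[C@H](CCCCC)O1 | intermediate
11 | 1-[(2R,4S,5S)-4-[(tert-butyldimethylsilyl)oxy]-5-pentyloxolan-2-yl]dec-9-en-1-one | C=CCCCCCCCC(=O)[C@H]1C[C@H](O[Si](C)(C)C(C)(C)C)[C@H](CCCCC)O1 | intermediate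
12 | 1-[(2R,4S,5S)-4-hydroxy-5-pentyloxolan-2-yl]dec-9-en-1-one | C=CCCCCCCCC(=O)[C@H]1C[C@H](O)[C@H](CCCCC)O1 | intermediate
13 | octadecanoyl chloride | CCCCCCCCCCCCCCCCCC(Cl)=O | starting material
14 | (2S,3S,5R)-5-(dec-9-enoyl)-2-pentyloxolan-3-yl octadecanoate | C=CCCCCCCCC(=O)[C@H]1C[C@H](OC(=O)CCCCCCCCCCCCCCCCC)[C@H](CCCCC)O1 | intermediate
15 | (2S,3S,5R)-5-[(1R)-1-hydroxydec-9-en-1-yl]-2-pentyloxolan-3-yl octadecanoate | C=CCCCCCCC[C@@H](O)[C@H]1C[C@H](OC(=O)CCCCCCCCCCCCCCCCC)[C@H](CCCCC)O1 | target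

Total step count: 10. Longest linear sequence: 8 (steps 1, 2, 3, 6, 7, 8, 9, 10).

**Steps most likely to fail**

Step 6. The oxiranyllithium may collapse (carbenoid dimerisation, 1,2-hydride shift, BF3-induced ring opening of its own epoxide) before it alkylates, or the oxetane may be opened unselectively. The fallback makes the C8–C9 bond with a vinyl anion and uses only known reaction types. It sets out from oxetane 4. Commercial dec-9-enal would be converted by Takai iodo-olefination (CHI3, CrCl2) into (1E)-1-iodoundeca-1,10-diene F1. Iodine–lithium exchange (t-BuLi, Et2O, −78 °C) and addition to 4/BF3·OEt2 should give (6S,7S,9E)-7-[(tert-butyldimethylsilyl)oxy]nonadeca-9,18-dien-6-ol F2. Shi epoxidation of the trans-disubstituted alkene (the antipode of the D-fructose-derived ketone, chosen to give the 9S,10S epoxide; Oxone, buffered) should leave the terminal alkene alone and give epoxy alcohol 9, which closes with CSA to 10, where the route is rejoined.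

Step 10. Hydride delivery may show poor facial selectivity (a competing chelated pathway) or attack the stearate. The fallback inverts C10 instead of reducing a ketone and sets out from alcohol 10. Mitsunobu reaction with chloroacetic acid (PPh3, DIAD) should give (1R)-1-[(2R,4S,5S)-4-[(tert-butyldimethylsilyl)oxy]-5-pentyloxolan-2-yl]dec-9-en-1-yl chloroacetate F3. HF·pyridine should give (1R)-1-[(2R,4S,5S)-4-hydroxy-5-pentyloxolan-2-yl]dec-9-en-1-yl chloroacetate F4. Acylation with 13 (pyridine, DMAP) should give (2S,3S,5R)-5-[(1R)-1-(chloroacetoxy)dec-9-en-1-yl]-2-pentyloxolan-3-yl octadecanoate F5. Thiourea/NaHCO3 in EtOH should remove only the chloroacetate and give 15 directly.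

Step 2. Hydride delivery to the small, nearly flat oxetanone may show poor facial selectivity, so that the trans alcohol forms as well. The fallback corrects C7 at the esterification stage and sets out from ketone 2. The separated trans isomer (2S,3R)-2-pentyloxetan-3-ol F6 would be silylated to tert-butyldimethyl{[(2S,3R)-2-pentyloxetan-3-yl]oxy}silane F7. Under the conditions of step 6 this should pass through (6S,7R)-7-[(tert-butyldimethylsilyl)oxy]-8-[(2S,3S)-3-(non-8-en-1-yl)oxiran-2-yl]octan-6-ol F8 (not isolated) to (1S)-1-[(2R,4R,5S)-4-[(tert-butyldimethylsilyl)oxy]-5-pentyloxolan-2-yl]dec-9-en-1-ol F9. Dess–Martin oxidation should give 1-[(2R,4R,5S)-4-[(tert-butyldimethylsilyl)oxy]-5-pentyloxolan-2-yl]dec-9-en-1-one F10, and HF·pyridine should give 1-[(2R,4R,5S)-4-hydroxy-5-pentyloxolan-2-yl]dec-9-en-1-one F11. Mitsunobu esterification with stearic acid (PPh3, DIAD) would then invert C7 and give 14, where the route is rejoined.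

Further compounds
F1 | step 6 | (1E)-1-iodoundeca-1,10-diene | I/C=C/CCCCCCCC=C
F2 | step 6 | (6S,7S,9E)-7-[(tert-butyldimethylsilyl)oxy]nonadeca-9,18-dien-6-ol | CCCCC[C@H](O)[C@@H](O[Si](C)(C)C(C)(C)C)C/C=C/CCCCCCCC=C
F3 | step 10 | (1R)-1-[(2R,4S,5S)-4-[(tert-butyldimethylsilyl)oxy]-5-pentyloxolan-2-yl]dec-9-en-1-yl chloroacetate | C=CCCCCCCC[C@@H](OC(=O)CCl)[C@H]1C[C@H](O[Si](C)(C)C(C)(C)C)[C@H](CCCCC)O1
F4 | step 10 | (1R)-1-[(2R,4S,5S)-4-hydroxy-5-pentyloxolan-2-yl]dec-9-en-1-yl chloroacetate | C=CCCCCCCC[C@@H](OC(=O)CCl)[C@H]1C[C@H](O)[C@H](CCCCC)O1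
F5 | step 10 | (2S,3S,5R)-5-[(1R)-1-(chloroacetoxy)dec-9-en-1-yl]-2-pentyloxolan-3-yl octadecanoate | C=CCCCCCCC[C@@H](OC(=O)CCl)[C@H]1C[C@H](OC(=O)CCCCCCCCCCCCCCCCC)[C@H](CCCCC)O1
F6 | step 2 | (2S,3R)-2-pentyloxetan-3-ol (trans) | CCCCC[C@@H]1OC[C@H]1O
F7 | step 2 | tert-butyldimethyl{[(2S,3R)-2-pentyloxetan-3-yl]oxy}silane | CCCCC[C@@H]1OC[C@H]1O[Si](C)(C)C(C)(C)C
F8 | step 2 | (6S,7R)-7-[(tert-butyldimethylsilyl)oxy]-8-[(2S,3S)-3-(non-8-en-1-yl)oxiran-2-yl]octan-6-ol | CCCCC[C@H](O)[C@H](O[Si](C)(C)C(C)(C)C)C[C@@H]1O[C@H]1CCCCCCCC=C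
F9 | step 2 | (1S)-1-[(2R,4R,5S)-4-[(tert-butyldimethylsilyl)oxy]-5-pentyloxolan-2-yl]dec-9-en-1-ol | C=CCCCCCCC[C@H](O)[C@H]1C[C@@H](O[Si](C)(C)C(C)(C)C)[C@H](CCCCC)O1
F10 | step 2 | 1-[(2R,4R,5S)-4-[(tert-butyldimethylsilyl)oxy]-5-pentyloxolan-2-yl]dec-9-en-1-one | C=CCCCCCCCC(=O)[C@H]1C[C@@H](O[Si](C)(C)C(C)(C)C)[C@H](CCCCC)O1
F11 | step 2 | 1-[(2R,4R,5S)-4-hydroxy-5-pentyloxolan-2-yl]dec-9-en-1-one | C=CCCCCCCCC(=O)[C@H]1C[C@@H](O)[C@H](CCCCC)O1
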